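## Retrosynthetic overview

- Target ⇐ removal of two MOM groups ⇐ (2S)-flavanone, made by rhodium-catalysed asymmetric 1,4-addition of (4-hydroxyphenyl)boronic acid (ring B, from 4-bromophenol) to an 8-alkyl-5,7-bis(MOM-oxy)chromone.
- Chromone (ring C) ⇐ ortho-formylation of a 2-alkylphenol, ethynyl addition, oxidation and 6-endo oxa-Michael closure.
- Isopropenyl group ⇐ Zweifel olefination (stereoretentive 1,2-metallate shift) of a secondary boronic ester.
- Key step: enantioselective palladium-induced 1,2-metallate shift (conjunctive coupling) of an alkyl(vinyl)boron ate complex with a 2-bromo-3,5-dioxygenated phenol silyl ether; it forms the aryl–CH2 and CH–alkyl bonds and the side-chain stereocentre.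
- Aryl bromide ⇐ resorcinol by MOM protection, meta C–H borylation/oxidation, ortho-bromination and silylation. Ring order: A (bought) → C → B attached last.

Assumption: the sense of induction of the two ligand-controlled steps (6 and 12) is assigned by analogy with the closest reported cases; if the first run shows the opposite sense (Mosher analysis of an oxidised aliquot of the boronate, chiral HPLC of the flavanone), the commercial ligand antipode is used.

## Route

Step 1
Reactants: 1 resorcinol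
Product: 2 1,3-bis(methoxymethoxy)benzene
Conditions: MOMCl (2.5 equiv), i-Pr2NEt (3 equiv), CH2Cl2, 0 °C → rt
Reagents that add atoms: chloromethyl methyl ether, COCCl
Why: Williamson-type O-alkylation of both phenols gives acetal ethers that survive every basic, organometallic and oxidative step that follows.

Step 2
Reactants: 2 1,3-bis(methoxymethoxy)benzene
Product: 4 3,5-bis(methoxymethoxy)phenol, via arylboronic ester 3 (not isolated)
Conditions: [Ir(OMe)(cod)]2 (1.5 mol%), 4,4′-di-tert-butyl-2,2′-bipyridine (3 mol%), B2pin2 (1.0 equiv), THF, 80 °C; then 30% H2O2, aq. NaOH, 0 °C → rt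
Reagents that add atoms: bis(pinacolato)diboron, CC1(C)OB(OC1(C)C)B1OC(C)(C)C(C)(C)O1 (boron and pinacolate of 3 only); hydrogen peroxide, OO
Why: Sterically governed iridium-catalysed C–H borylation (Hartwig–Miyaura type) occurs only meta to both OMOM groups, and boronate oxidation gives the one free phenol that later becomes the ring oxygen O1.

Step 3
Reactants: 4 3,5-bis(methoxymethoxy)phenol
Product: 5 2-bromo-3,5-bis(methoxymethoxy)phenol
Conditions: NBS (1.0 equiv), i-Pr2NH (10 mol%), CH2Cl2, −78 °C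
Reagents that add atoms: N-bromosuccinimide, O=C1CCC(=O)N1Br
Why: Amine-mediated ortho-selective electrophilic aromatic bromination, in which the N-bromoamine is delivered by hydrogen bonding to the phenol OH while the para position is flanked by two OMOM groups.

Step 4
Reactants: 5 2-bromo-3,5-bis(methoxymethoxy)phenol
Product: 6 [2-bromo-3,5-bis(methoxymethoxy)phenoxy](tert-butyl)dimethylsilane
Conditions: TBSCl (1.3 equiv), imidazole (2.5 equiv), DMF, rt
Reagents that add atoms: tert-butyldimethylsilyl chloride, CC(C)(C)[Si](C)(C)Cl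
Why: Silylation masks the acidic OH, which would otherwise protonate the boron ate complex of step 6, with a group that methoxide removes again in step 7.

Step 5
Reactants: 7 4-bromo-2-methylbut-1-ene
Product: 9 4,4,5,5-tetramethyl-2-(3-methylbut-3-en-1-yl)-1,3,2-dioxaborolane, via alkylmagnesium bromide 8 (not isolated)
Conditions: Mg, THF, 40 °C; then 2-isopropoxy-4,4,5,5-tetramethyl-1,3,2-dioxaborolane, −78 °C → rt; aq. NH4Cl
Reagents that add atoms: magnesium, [Mg] (in 8 only); 2-isopropoxy-4,4,5,5-tetramethyl-1,3,2-dioxaborolane, CC(C)OB1OC(C)(C)C(C)(C)O1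
Why: Magnesium insertion followed by borylation with displacement of isopropoxide gives the primary alkylboronic ester that carries the C5 arm of the side chain.

Step 6
Reactants: 9 4,4,5,5-tetramethyl-2-(3-methylbut-3-en-1-yl)-1,3,2-dioxaborolane, 10 vinylmagnesium bromide, 6 [2-bromo-3,5-bis(methoxymethoxy)phenoxy](tert-butyl)dimethylsilane
Product: 12 tert-butyl{3,5-bis(methoxymethoxy)-2-[(2R)-5-methyl-2-(4,4,5,5-tetramethyl-1,3,2-dioxaborolan-2-yl)hex-5-en-1-yl]phenoxy}dimethylsilane, via vinylboron ate complex 11 (not isolated)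
Conditions: 9 (1.3 equiv), 10 (1.25 equiv), THF, 0 °C → rt; then NaOTf (2.5 equiv), Pd(OAc)2 (3 mol%), MandyPhos ligand 1,1′-bis[bis(4-methoxy-3,5-dimethylphenyl)phosphino]-2,2′-bis[α-(dimethylamino)benzyl]ferrocene (3.6 mol%, antipode giving (R)-12), 6 (1.0 equiv), THF/DMSO, 50 °C
Reagents that add atoms: none
Why: Proposed new method: enantioselective palladium-catalysed conjunctive cross-coupling has not been shown with a 2,6-dioxygenated, di-ortho-substituted electron-rich aryl bromide; oxidative addition of 6 to zerovalent palladium and bromide abstraction by NaOTf should give a cationic aryl–divalent-palladium species that binds the vinyl group of 11 and triggers anti 1,2-migration of the 3-methylbut-3-enyl group from boron to the α-carbon (the ligand-controlled, enantio-determining 1,2-metallate shift that sets the (R) centre), after which C(sp3)–C(sp2) reductive elimination, helped by the two ortho substituents, forms the aryl–CH2 bond; the closest known reaction type is the conjunctive coupling of organomagnesium-derived vinylboron ate complexes with unhindered aryl triflates and bromides.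

Step 7
Reactants: 12 tert-butyl{3,5-bis(methoxymethoxy)-2-[(2R)-5-methyl-2-(4,4,5,5-tetramethyl-1,3,2-dioxaborolan-2-yl)hex-5-en-1-yl]phenoxy}dimethylsilane, 13 2-bromopropene
Product: 18 3,5-bis(methoxymethoxy)-2-[(2R)-5-methyl-2-(prop-1-en-2-yl)hex-5-en-1-yl]phenol, via isopropenyllithium 14 (not isolated), via alkenylboron ate complex 15 (not isolated), via iodoalkylboronic ester 16 (not isolated), via silyl ether 17 (not isolated)
Conditions: 13 (1.6 equiv), t-BuLi (3.2 equiv), Et2O, −78 °C; 12, THF, −78 °C; I2 (1.6 equiv), THF, −78 °C; NaOMe (8 equiv), MeOH, −78 °C → rt, 4 h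
Reagents that add atoms: tert-butyllithium, [Li]C(C)(C)C (lithium of 14 and 15 only); iodine, II (iodine of 16 only)
Why: Zweifel olefination, in which iodination of the alkenyl ate complex triggers a 1,2-metallate shift of the secondary alkyl group with retention at the migrating carbon and methoxide-induced anti elimination releases the isopropenyl group, so the (R) centre is carried over unchanged, while the excess NaOMe also cleaves the aryl silyl ether.

Step 8
Reactants: 18 3,5-bis(methoxymethoxy)-2-[(2R)-5-methyl-2-(prop-1-en-2-yl)hex-5-en-1-yl]phenol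
Product: 19 2-hydroxy-4,6-bis(methoxymethoxy)-3-[(2R)-5-methyl-2-(prop-1-en-2-yl)hex-5-en-1-yl]benzaldehyde
Conditions: MgCl2 (3 equiv), Et3N (6 equiv), (CH2O)n (8 equiv), MeCN, reflux
Reagents that add atoms: formaldehyde (as paraformaldehyde), C=O
Why: Magnesium-mediated ortho-formylation (Casnati–Skattebøl type) is ortho-specific through the magnesium phenoxide, and the only free ortho position is the future C4a, so no acid touches the MOM groups or the alkenes.

Step 9
Reactants: 19 2-hydroxy-4,6-bis(methoxymethoxy)-3-[(2R)-5-methyl-2-(prop-1-en-2-yl)hex-5-en-1-yl]benzaldehyde, 20 ethynylmagnesium bromide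
Product: 21 1-{2-hydroxy-4,6-bis(methoxymethoxy)-3-[(2R)-5-methyl-2-(prop-1-en-2-yl)hex-5-en-1-yl]phenyl}prop-2-yn-1-ol
Conditions: 20 (3 equiv), THF, 0 °C → rt; aq. NH4Cl
Reagents that add atoms: none
Why: 1,2-Addition of the alkynylmagnesium halide to the aldehyde after deprotonation of the phenol supplies C2 and C3; the new carbinol centre is uncontrolled and is destroyed in step 10.

Step 10
Reactants: 21 1-{2-hydroxy-4,6-bis(methoxymethoxy)-3-[(2R)-5-methyl-2-(prop-1-en-2-yl)hex-5-en-1-yl]phenyl}prop-2-yn-1-ol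
Product: 23 5,7-bis(methoxymethoxy)-8-[(2R)-5-methyl-2-(prop-1-en-2-yl)hex-5-en-1-yl]-4H-chromen-4-one, via ynone 22 (not isolated)
Conditions: MnO2 (15 equiv), CH2Cl2, rt; filter; K2CO3 (0.2 equiv), acetone, rt
Reagents that add atoms: none
Why: MnO2 oxidation of the benzylic–propargylic alcohol gives an ynone that closes ring C by base-catalysed 6-endo-dig oxa-Michael addition of the only free phenol, which fixes the side chain at C8.

Step 11
Reactants: 24 4-bromophenol
Product: 27 (4-hydroxyphenyl)boronic acid, via lithium 4-lithiophenolate 25 (not isolated), via aryltriisopropoxyborate 26 (not isolated)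
Conditions: t-BuLi (3.1 equiv), THF, −78 °C; B(OiPr)3 (1.5 equiv), −78 °C → rt; 1 M HCl to pH 5
Reagents that add atoms: tert-butyllithium, [Li]C(C)(C)C (lithium of 25 and 26 only); triisopropyl borate, CC(C)OB(OC(C)C)OC(C)C; water, O
Why: Deprotonation, bromine–lithium exchange on the lithium phenoxide and borylation give the ring B boronic acid without a protecting group.

Step 12
Reactants: 23 5,7-bis(methoxymethoxy)-8-[(2R)-5-methyl-2-(prop-1-en-2-yl)hex-5-en-1-yl]-4H-chromen-4-one, 27 (4-hydroxyphenyl)boronic acid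
Product: 28 (2S)-2-(4-hydroxyphenyl)-5,7-bis(methoxymethoxy)-8-[(2R)-5-methyl-2-(prop-1-en-2-yl)hex-5-en-1-yl]-2,3-dihydro-4H-chromen-4-one
Conditions: [Rh(OH)(cod)]2 (1.5 mol%), (S)-(6,6′-dimethoxybiphenyl-2,2′-diyl)bis[bis(3,4,5-trifluorophenyl)phosphine] (3.3 mol%), 27 (3 equiv), toluene/H2O (10:1), 40 °C
Reagents that add atoms: none
Why: Rhodium-catalysed asymmetric 1,4-addition of an arylboronic acid to a chromone (Hayashi–Miyaura reaction) under base-free conditions sets C2 as (S) under control of the electron-poor biaryl diphosphine, the remote side-chain centre having no influence, and avoids base-induced ring opening of the flavanone.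

Step 13
Reactants: 28 (2S)-2-(4-hydroxyphenyl)-5,7-bis(methoxymethoxy)-8-[(2R)-5-methyl-2-(prop-1-en-2-yl)hex-5-en-1-yl]-2,3-dihydro-4H-chromen-4-one
Product: 29 remangiflavanone A
Conditions: HCl (1.25 M in MeOH), THF, 40 °C
Reagents that add atoms: none
Why: Acid-catalysed acetal methanolysis removes both MOM groups under conditions that are used for prenylated flavanones and leave the 1,1-disubstituted alkenes and both stereocentres untouched.

## Compound list

1 | resorcinol | Oc1cccc(O)c1 | starting material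
2 | 1,3-bis(methoxymethoxy)benzene | COCOc1cccc(OCOC)c1 | intermediate
3 | 2-[3,5-bis(methoxymethoxy)phenyl]-4,4,5,5-tetramethyl-1,3,2-dioxaborolane | COCOc1cc(OCOC)cc(c1)B1OC(C)(C)C(C)(C)O1 | intermediate
4 | 3,5-bis(methoxymethoxy)phenol | COCOc1cc(O)cc(OCOC)c1 | intermediate
5 | 2-bromo-3,5-bis(methoxymethoxy)phenol | COCOc1cc(O)c(Br)c(OCOC)c1 | intermediate
6 | [2-bromo-3,5-bis(methoxymethoxy)phenoxy](tert-butyl)dimethylsilane | COCOc1cc(O[Si](C)(C)C(C)(C)C)c(Br)c(OCOC)c1 | intermediate
7 | 4-bromo-2-methylbut-1-ene | C=C(C)CCBr | starting material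
8 | (3-methylbut-3-en-1-yl)magnesium bromide | C=C(C)CC[Mg]Br | intermediate
9 | 4,4,5,5-tetramethyl-2-(3-methylbut-3-en-1-yl)-1,3,2-dioxaborolane | C=C(C)CCB1OC(C)(C)C(C)(C)O1 | intermediate
10 | vinylmagnesium bromide | C=C[Mg]Br | starting material
11 | bromomagnesium (3-methylbut-3-en-1-yl)(pinacolato)(vinyl)borate | C=C(C)CC[B-]1(C=C)OC(C)(C)C(C)(C)O1.[Mg+2].[Br-] | intermediate
12 | tert-butyl{3,5-bis(methoxymethoxy)-2-[(2R)-5-methyl-2-(4,4,5,5-tetramethyl-1,3,2-dioxaborolan-2-yl)hex-5-en-1-yl]phenoxy}dimethylsilane | C=C(C)CC[C@H](Cc1c(O[Si](C)(C)C(C)(C)C)cc(OCOC)cc1OCOC)B1OC(C)(C)C(C)(C)O1 | intermediate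
13 | 2-bromopropene | C=C(C)Br | starting material
14 | prop-1-en-2-yllithium | [Li]C(C)=C | intermediate
15 | lithium [(2R)-1-{2-[(tert-butyldimethylsilyl)oxy]-4,6-bis(methoxymethoxy)phenyl}-5-methylhex-5-en-2-yl](pinacolato)(prop-1-en-2-yl)borate | C=C(C)CC[C@H](Cc1c(O[Si](C)(C)C(C)(C)C)cc(OCOC)cc1OCOC)[B-]1(C(C)=C)OC(C)(C)C(C)(C)O1.[Li+] | intermediate
16 | tert-butyl{2-[(2R)-2-[1-iodo-2-(4,4,5,5-tetramethyl-1,3,2-dioxaborolan-2-yl)propan-2-yl]-5-methylhex-5-en-1-yl]-3,5-bis(methoxymethoxy)phenoxy}dimethylsilane (both configurations at the boron-bearing carbon) | C=C(C)CC[C@H](Cc1c(O[Si](C)(C)C(C)(C)C)cc(OCOC)cc1OCOC)C(C)(CI)B1OC(C)(C)C(C)(C)O1 | intermediate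
17 | tert-butyl{3,5-bis(methoxymethoxy)-2-[(2R)-5-methyl-2-(prop-1-en-2-yl)hex-5-en-1-yl]phenoxy}dimethylsilane | C=C(C)CC[C@H](Cc1c(O[Si](C)(C)C(C)(C)C)cc(OCOC)cc1OCOC)C(C)=C | intermediate
18 | 3,5-bis(methoxymethoxy)-2-[(2R)-5-methyl-2-(prop-1-en-2-yl)hex-5-en-1-yl]phenol | C=C(C)CC[C@H](Cc1c(O)cc(OCOC)cc1OCOC)C(C)=C | intermediate
19 | 2-hydroxy-4,6-bis(methoxymethoxy)-3-[(2R)-5-methyl-2-(prop-1-en-2-yl)hex-5-en-1-yl]benzaldehyde | C=C(C)CC[C@H](Cc1c(O)c(C=O)c(OCOC)cc1OCOC)C(C)=C | intermediate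
20 | ethynylmagnesium bromide | C#C[Mg]Br | starting material
21 | 1-{2-hydroxy-4,6-bis(methoxymethoxy)-3-[(2R)-5-methyl-2-(prop-1-en-2-yl)hex-5-en-1-yl]phenyl}prop-2-yn-1-ol (both carbinol epimers) | C=C(C)CC[C@H](Cc1c(O)c(C(O)C#C)c(OCOC)cc1OCOC)C(C)=C | intermediate
22 | 1-{2-hydroxy-4,6-bis(methoxymethoxy)-3-[(2R)-5-methyl-2-(prop-1-en-2-yl)hex-5-en-1-yl]phenyl}prop-2-yn-1-one | C=C(C)CC[C@H](Cc1c(O)c(C(=O)C#C)c(OCOC)cc1OCOC)C(C)=C | intermediate
23 | 5,7-bis(methoxymethoxy)-8-[(2R)-5-methyl-2-(prop-1-en-2-yl)hex-5-en-1-yl]-4H-chromen-4-one | C=C(C)CC[C@H](Cc1c(OCOC)cc(OCOC)c2c1occc2=O)C(C)=C | intermediate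
24 | 4-bromophenol | Oc1ccc(Br)cc1 | starting material
25 | lithium 4-lithiophenolate | [Li]Oc1ccc([Li])cc1 | intermediate
26 | dilithium triisopropoxy(4-oxidophenyl)borate | [Li+].[Li+].[O-]c1ccc(cc1)[B-](OC(C)C)(OC(C)C)OC(C)C | intermediate
27 | (4-hydroxyphenyl)boronic acid | OB(O)c1ccc(O)cc1 | intermediate
28 | (2S)-2-(4-hydroxyphenyl)-5,7-bis(methoxymethoxy)-8-[(2R)-5-methyl-2-(prop-1-en-2-yl)hex-5-en-1-yl]-2,3-dihydro-4H-chromen-4-one | C=C(C)CC[C@H](Cc1c(OCOC)cc(OCOC)c2c1O[C@H](c1ccc(O)cc1)CC2=O)C(=C)C | intermediate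
29 | remangiflavanone A, (2S)-5,7-dihydroxy-2-(4-hydroxyphenyl)-8-[(2R)-5-methyl-2-(prop-1-en-2-yl)hex-5-en-1-yl]-2,3-dihydro-4H-chromen-4-one | C=C(C)CC[C@H](Cc1c(O)cc(O)c2c1O[C@H](c1ccc(O)cc1)CC2=O)C(=C)C | target

## Step count and risks

Total step count: 13. Longest linear sequence: 11 steps (1–4, 6–10, 12, 13); steps 5 and 11 are one-step branches.

**Step 6 (the proposed new step).** The di-ortho-oxygenated, electron-rich bromide 6 may add too slowly to palladium, or the hindered aryl–palladium species may give Heck-type by-products or low selectivity. The fallback uses known chemistry and sets out from 6. Bromine–lithium exchange (t-BuLi, THF, −78 °C) and trapping with 2-(chloromethyl)-4,4,5,5-tetramethyl-1,3,2-dioxaborolane, then warming, give by Matteson homologation the benzylic boronic ester tert-butyl{3,5-bis(methoxymethoxy)-2-[(4,4,5,5-tetramethyl-1,3,2-dioxaborolan-2-yl)methyl]phenoxy}dimethylsilane F3. Commercial 4-methylpent-4-en-1-ol is converted with N,N-diisopropylcarbamoyl chloride into 4-methylpent-4-en-1-yl N,N-diisopropylcarbamate F4. Lithiation–borylation (s-BuLi, (−)-sparteine, Et2O, −78 °C; then F3; then MgBr2·OEt2, reflux) removes the pro-S proton, borylates with retention and moves the benzyl group from boron to carbon with inversion. This gives the (R)-boronic ester and returns the route to 12.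

**Step 3.** Bromination may also occur para to the hydroxyl or twice. The fallback sets out from 4. Carbamoylation (ClCONEt2, K2CO3, MeCN, reflux) gives 3,5-bis(methoxymethoxy)phenyl N,N-diethylcarbamate F1. Directed ortho-metalation (s-BuLi, TMEDA, THF, −78 °C), which the carbamate steers to the position between itself and an OMOM group, and quenching with BrCCl2CCl2Br at −78 °C give 2-bromo-3,5-bis(methoxymethoxy)phenyl N,N-diethylcarbamate F2. Hydrolysis of the carbamate (NaOH, EtOH/H2O, reflux) returns the route to 5.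

**Step 12.** The electron-rich, 5,7,8-trisubstituted chromone may be a poor acceptor, and the electron-rich boronic acid may protodeboronate. The fallback sets out from 19 and builds ring C by Claisen–Schmidt condensation and oxa-Michael closure instead.
- MeMgBr (3 equiv, THF, 0 °C) gives the methyl carbinol F5, and MnO2 (CH2Cl2) gives the methyl ketone F6.
- 24 is protected (MOMCl, i-Pr2NEt) as 1-bromo-4-(methoxymethoxy)benzene F7 and formylated (n-BuLi, THF, −78 °C; DMF) to 4-(methoxymethoxy)benzaldehyde F8.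
- Condensation of F6 with F8 (KOH, EtOH, rt) gives the 2′-hydroxychalcone F9.
- NaOAc in refluxing EtOH closes ring C to the tris-MOM flavanone as a pair of C2 epimers, the (2S) flavanone F10 and the (2R) flavanone F11. These are diastereomers and are separated by preparative HPLC; F11 is re-equilibrated under the same NaOAc conditions.
- Acid methanolysis of F10 under the conditions of step 13 rejoins the route at 29.

## Further compounds

F1 | step 3 | 3,5-bis(methoxymethoxy)phenyl N,N-diethylcarbamate | CCN(CC)C(=O)Oc1cc(OCOC)cc(OCOC)c1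
F2 | step 3 | 2-bromo-3,5-bis(methoxymethoxy)phenyl N,N-diethylcarbamate | CCN(CC)C(=O)Oc1cc(OCOC)cc(OCOC)c1Br
F3 | step 6 | tert-butyl{3,5-bis(methoxymethoxy)-2-[(4,4,5,5-tetramethyl-1,3,2-dioxaborolan-2-yl)methyl]phenoxy}dimethylsilane | COCOc1cc(O[Si](C)(C)C(C)(C)C)c(CB2OC(C)(C)C(C)(C)O2)c(OCOC)c1
F4 | step 6 | 4-methylpent-4-en-1-yl N,N-diisopropylcarbamate | C=C(C)CCCOC(=O)N(C(C)C)C(C)C
F5 | step 12 | 1-{2-hydroxy-4,6-bis(methoxymethoxy)-3-[(2R)-5-methyl-2-(prop-1-en-2-yl)hex-5-en-1-yl]phenyl}ethan-1-ol (both carbinol epimers) | C=C(C)CC[C@H](Cc1c(O)c(C(C)O)c(OCOC)cc1OCOC)C(C)=C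
F6 | step 12 | 1-{2-hydroxy-4,6-bis(methoxymethoxy)-3-[(2R)-5-methyl-2-(prop-1-en-2-yl)hex-5-en-1-yl]phenyl}ethan-1-one | C=C(C)CC[C@H](Cc1c(O)c(C(C)=O)c(OCOC)cc1OCOC)C(C)=C
F7 | step 12 | 1-bromo-4-(methoxymethoxy)benzene | COCOc1ccc(Br)cc1
F8 | step 12 | 4-(methoxymethoxy)benzaldehyde | COCOc1ccc(C=O)cc1
F9 | step 12 | (2E)-1-{2-hydroxy-4,6-bis(methoxymethoxy)-3-[(2R)-5-methyl-2-(prop-1-en-2-yl)hex-5-en-1-yl]phenyl}-3-[4-(methoxymethoxy)phenyl]prop-2-en-1-one | C=C(C)CC[C@H](Cc1c(O)c(C(=O)/C=C/c2ccc(OCOC)cc2)c(OCOC)cc1OCOC)C(C)=C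
F10 | step 12 | (2S)-5,7-bis(methoxymethoxy)-2-[4-(methoxymethoxy)phenyl]-8-[(2R)-5-methyl-2-(prop-1-en-2-yl)hex-5-en-1-yl]-2,3-dihydro-4H-chromen-4-one | C=C(C)CC[C@H](Cc1c(OCOC)cc(OCOC)c2c1O[C@H](c1ccc(OCOC)cc1)CC2=O)C(=C)C
F11 | step 12 | (2R)-5,7-bis(methoxymethoxy)-2-[4-(methoxymethoxy)phenyl]-8-[(2R)-5-methyl-2-(prop-1-en-2-yl)hex-5-en-1-yl]-2,3-dihydro-4H-chromen-4-one | C=C(C)CC[C@H](Cc1c(OCOC)cc(OCOC)c2c1O[C@@H](c1ccc(OCOC)cc1)CC2=O)C(=C)C
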